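**Proposed synthesis of CNP0124388.1 (18): ring C by an o-quinone methide [4+2] annulation, then a C4-directed hydroboration**

## Analysis of the target

Target 18 is a 4-arylflavan-3-ol. It is a chroman (ring A fused to pyran ring C, made of O1, C2, C3, C4, C4a, C8a) with catechol ring B on C2, a secondary OH on C3 and the 2,4-dihydroxy-3-methoxyphenyl ring D on C4; ring A carries only the 7-OH (5-deoxy series). The SMILES reads (2R,3S,4R): 2,3-trans and 3,4-trans, so the two aryl groups are cis to each other, the 3-OH lies on the other face, and all three substituents are equatorial on the half-chair.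

The feature that drives the plan is C4. It is a benzhydryl carbon between two nearly identical 2,4-dioxygenated rings: ring A (C4a, with O1 on C8a and OH on C7) and ring D (C1'', with OH on C2'' and C4''). They differ only in the 3''-OMe and in which ortho oxygen is tied to C2. The array O1–C8a=C4a–C4 is therefore a latent ortho-quinone methide with C4 as its methide carbon.

The sensitive groups are five phenols (one catechol, prone to oxidation) and the C2–O1 benzylic aryl ether para to the 4'-OH. Base opens ring C through a B-ring quinone methide, which epimerises C2 and allows reclosure through the 2''-OH of ring D. Acid can ionise C2–O1 and the C4–aryl bond.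

The synthesis is hard for three reasons. Three contiguous stereocentres, one a diarylmethine, must be set in absolute terms. No cheap chiral-pool flavan exists in the 5-deoxy series. And the route must decide which of the two resorcinol-type rings becomes part of the chroman, with an endgame that is neutral and non-oxidising.

## Retrosynthetic reasoning

**18 from 17.** Only O–benzyl bonds are cut. All five phenols are masked as benzyl ethers in pentabenzyl ether 17, so one neutral hydrogenolysis ends the route and no acid or base touches the free polyphenol. The forward step must leave C2–O1 and the C4 benzhydryl C–H intact.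

**17 from 15.** The C3–O and C2–H bonds are cut together, leading back to the 4H-chromene 15 (C2=C3 enol ether, C4 stereocentre in place). A syn hydroboration–oxidation places boron on C3 and hydrogen on C2 from the face opposite the C4 aryl group. That single addition gives 3-OH trans to the 4-aryl group, 2-aryl trans to 3-OH and 2-aryl cis to 4-aryl, which is the complete relative configuration of 18. C2 and C3 are thus set as a vicinal pair by C4 alone (via alkylborane 16).

**15 from 7 and 12 (key disconnection).** Ring C is cut across O1–C2 and C3–C4. C4 is the methide carbon of the o-quinone methide 13, which forms from benzhydrol 7 by loss of water. The enamide 12 supplies C2 (with ring B) and C3. The forward reaction is a chiral-phosphoric-acid-catalysed formal [4+2] annulation to the 2-acetamidochroman 14, followed by acid-induced loss of acetamide. It closes the pyran ring, joins all three aryl rings and sets C4 in absolute terms. The cut is made here and not at C4–C1'' because ring D then sits on the methide carbon from the start. The free 2-OH of ring A, with both D-ring oxygens benzylated, decides which ring becomes the chroman.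

**7 from 3 and 4; 3 from 2 from 1.** The C4–C1'' bond of racemic 7 comes from 1,2-addition of aryllithium 5 (from bromide 3) to the phenolate 6 of aldehyde 4. The carbinol centre needs no control because it becomes planar in 13. Bromide 3 comes from regioselective bromination of dibenzyl ether 2, made from diol 1.

**12 from 9 from 8.** The C2–C3 bond and the nitrogen of 12 come from methyl addition to nitrile 9 (via N-magnesio ketimine 10), N-acetylation to 11 and tautomerisation. Nitrile 9 is the dibenzyl ether of 8.

## Alternatives that were turned down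

**Alternative 1: (textbook, biomimetic) cut C4–C1''.**
- Forward key step: Lewis-acid Friedel–Crafts reaction of the C4-activated, protected 5-deoxyflavan-3-ol A1 with 1 or 2.
- Step economy: A1 needs an enantioselective flavan-3-ol synthesis first (chalcone, 1,3-diarylpropene, asymmetric dihydroxylation, cyclisation), then C4 oxidation. That is about nine steps before the key step.
- Mechanism: the C4 cation of a 5-deoxy A ring is poorly stabilised, so the acid needed also ionises C2–O1.
- Nucleophile: after the first alkylation, 1 keeps a free position ortho/para to its hydroxyls and should over-alkylate, while 2 is sluggish.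
- Stereocontrol: 4α/4β selectivity rests only on the C3 substituent. 3,4-trans is favoured but not exclusive.
- It is also the route most chemists would draw first.

**Alternative 2: relay from C2; cut C4–C1'' and C3–O.**
- Forward key step: addition of 5 to the (2S)-flavanone A2, dehydration to the 2H-chromene A3, then syn hydroboration of C3=C4 anti to the 2-aryl group.
- The only catalyst-set centre would be C2, the most labile centre of the series. In A2 it is β to the ketone, so the basic, hindered aryllithium should favour enolisation and retro-oxa-Michael opening to the chalcone over addition.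
- In A3, C2 can racemise by 6π-electrocyclic ring opening to a vinyl o-quinone methide and by ionisation under the dehydration acid.
- The hydroboration would have to add to an alkene carbon that already carries two aryl groups.

**Alternative 3: open chain; close O1–C2 last.**
- Forward key step: asymmetric dihydroxylation of the (S,E)-1,1,3-triarylpropene A4, then benzylic etherification to close ring C.
- Making A4 as one enantiomer is the same problem as the target's C4: a diarylmethine whose two aryl groups differ only in a remote OMe and a protecting group.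
- The dihydroxylation next to C4 is a case of double diastereoselection.
- The SN1 closure at C2 is under thermodynamic control only.
- The stereotriad would need three separate events and the route would pass ten steps.

Key step: step 6

**Assumptions.** (i) Compounds 1, 4 and 8 are taken as commercially available. (ii) CIP ranks at C4 change between O-benzylated and free-phenol compounds (C1'' outranks C4a only while its ortho oxygen is benzylated). The descriptor letter at C4 therefore changes from S in 15–17 to R in 18 without any change in spatial arrangement.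

## Route

Step 1
Reactants: 1 2-methoxybenzene-1,3-diol (2-methoxyresorcinol)
Product: 2 1,3-bis(benzyloxy)-2-methoxybenzene
Conditions: BnBr (2.3 equiv), K2CO3, DMF, 60 °C
Reagents that add atoms: benzyl bromide, BrCc1ccccc1
Why: Williamson ether synthesis on both phenols; benzyl is chosen because all five phenol protecting groups can then leave in one neutral hydrogenolysis at the end.

Step 2
Reactants: 2 1,3-bis(benzyloxy)-2-methoxybenzene
Product: 3 1,3-bis(benzyloxy)-4-bromo-2-methoxybenzene
Conditions: NBS (1.0 equiv), MeCN, 0 °C to rt
Reagents that add atoms: N-bromosuccinimide, O=C1CCC(=O)N1Br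
Why: Electrophilic aromatic bromination; C4 and C6 are equivalent and each is para to one benzyloxy group and ortho to the other, whereas C5 is meta to both, so monobromination should be regioselective.

Step 3
Reactants: 3 1,3-bis(benzyloxy)-4-bromo-2-methoxybenzene; 4 4-(benzyloxy)-2-hydroxybenzaldehyde
Product: 7 [4-(benzyloxy)-2-hydroxyphenyl][2,4-bis(benzyloxy)-3-methoxyphenyl]methanol (racemic), via aryllithium 5 (not isolated), via sodium phenolate 6 (not isolated)
Conditions: 3, n-BuLi (1.05 equiv), THF, −78 °C; separately 4, NaH (1.0 equiv), THF, 0 °C; combine at −78 °C, warm to 0 °C; aq NH4Cl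
Reagents that add atoms: none
Why: Bromine–lithium exchange is faster than benzylic deprotonation at −78 °C, and deprotonating 4 beforehand avoids wasting aryllithium on the phenol; 1,2-addition to the aldehyde then forms the C4–C1'' bond. The carbinol centre is left racemic because it becomes planar in step 6.

Step 4
Reactants: 8 3,4-dihydroxybenzonitrile
Product: 9 3,4-bis(benzyloxy)benzonitrile
Conditions: BnBr (2.3 equiv), K2CO3, DMF, 60 °C
Reagents that add atoms: benzyl bromide, BrCc1ccccc1
Why: Williamson ether synthesis; the nitrile is inert under these conditions.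

Step 5
Reactants: 9 3,4-bis(benzyloxy)benzonitrile
Product: 12 N-{1-[3,4-bis(benzyloxy)phenyl]ethenyl}acetamide, via N-magnesio ketimine 10 (not isolated), via N-acetyl ketimine 11 (not isolated)
Conditions: MeMgBr (1.5 equiv), THF, 0 to 50 °C; then Ac2O (2 equiv), 0 °C to rt; aq NaHCO3
Reagents that add atoms: methylmagnesium bromide, C[Mg]Br; acetic anhydride, CC(=O)OC(C)=O
Why: Grignard addition to a nitrile stops at the N-metallo ketimine; N-acetylation in the same flask gives the N-acyl imine, which tautomerises to the conjugated enamide (one-pot enamide synthesis from nitriles).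

Step 6
Reactants: 7 [4-(benzyloxy)-2-hydroxyphenyl][2,4-bis(benzyloxy)-3-methoxyphenyl]methanol; 12 N-{1-[3,4-bis(benzyloxy)phenyl]ethenyl}acetamide
Product: 15 (4S)-7-(benzyloxy)-2-[3,4-bis(benzyloxy)phenyl]-4-[2,4-bis(benzyloxy)-3-methoxyphenyl]-4H-chromene, via o-quinone methide 13 (not isolated), via 2-acetamidochroman 14 (not isolated)
Conditions: (R)-TRIP (5 mol %), 12 (1.3 equiv), 4 Å MS, CHCl3, 0 °C to rt; then p-TsOH·H2O (10 mol %), rt
Reagents that add atoms: none
Why: The phosphoric acid dehydrates 7 to the (E)-o-quinone methide 13, which stays hydrogen-bonded to the catalyst through its carbonyl oxygen while the phosphoryl oxygen binds the N–H of 12. The enamide CH2 carbon (future C3) adds to the methide carbon (future C4) and the phenol oxygen closes on the N-acyliminium carbon (future C2); this is a formal inverse-electron-demand hetero-Diels–Alder reaction, and the closest known reaction type is the chiral-phosphoric-acid-catalysed [4+2] annulation of o-quinone methides generated in situ from 2-hydroxybenzhydrols with enamides and enecarbamates. Ring C is the only ring closed: seen stepwise, C3–C4 forms by intermolecular 1,4-addition and O1–C2 by 6-exo-trig attack of the phenol on the exocyclic C=N+ bond; seen as concerted, it is a [4+2] cycloaddition. C4 is the only stereocentre that survives and it is set by the catalyst, whose 3,3'-aryl groups leave one face of the bound methide open; the (R)-catalyst is written, the hand that delivers 4S must be confirmed on the first run, and the other hand is equally available. The aminal carbon C2 of 14 needs no control, because the added sulfonic acid expels acetamide through the 2-aryl oxocarbenium ion and proton loss is possible only from C3, which gives the C2=C3 enol ether 15. Regiochemistry follows from polarity (nucleophilic CH2 of 12 to electrophilic C4), and the choice of ring is secured by the substrate, since only ring A of 7 has a free ortho-OH while both D-ring oxygens are benzylated. The donor oxygens make 13 a stabilised o-quinone methide that should dimerise slowly, and enamides are among the strongest neutral π-nucleophiles toward such species.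

Step 7
Reactants: 15 (4S)-7-(benzyloxy)-2-[3,4-bis(benzyloxy)phenyl]-4-[2,4-bis(benzyloxy)-3-methoxyphenyl]-4H-chromene
Product: 17 (2R,3S,4S)-7-(benzyloxy)-2-[3,4-bis(benzyloxy)phenyl]-4-[2,4-bis(benzyloxy)-3-methoxyphenyl]-3,4-dihydro-2H-chromen-3-ol, via C3 alkylborane 16 (not isolated)
Conditions: BH3·THF (3 equiv), THF, 0 °C to rt; then 3 M NaOH, 30% H2O2, 0 °C to rt
Reagents that add atoms: hydrogen peroxide, OO
Why: Hydroboration–oxidation of a cyclic aryl enol ether: boron goes to C3 (β to O1 and non-benzylic) and hydrogen to C2 in a syn addition from the face opposite the pseudo-axial C4 aryl group, and oxidation proceeds with retention. This places 3-OH trans to the 4-aryl group and H-2 cis to the 3-OH, so the 2-aryl group is trans to 3-OH and cis to the 4-aryl group; C2 and C3 are both set by C4.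

Step 8
Reactants: 17 (2R,3S,4S)-7-(benzyloxy)-2-[3,4-bis(benzyloxy)phenyl]-4-[2,4-bis(benzyloxy)-3-methoxyphenyl]-3,4-dihydro-2H-chromen-3-ol
Product: 18 (2R,3S,4R)-2-(3,4-dihydroxyphenyl)-4-(2,4-dihydroxy-3-methoxyphenyl)-3,4-dihydro-2H-chromene-3,7-diol
Conditions: H2 (1 atm), 20% Pd(OH)2/C, degassed THF–MeOH, rt; filtration under argon
Reagents that add atoms: none
Why: Catalytic hydrogenolysis of the five aryl benzyl ethers under neutral conditions, which avoids the base-induced opening of ring C and acid ionisation at C2 or C4; the cyclic C2–O1 ether is expected to be cleaved far more slowly than the O–benzyl groups at 1 atm. No stereocentre is touched, and the change of the C4 descriptor from S to R is a CIP effect only.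

## Compound list

1 | 2-methoxybenzene-1,3-diol | COc1c(O)cccc1O | starting material
2 | 1,3-bis(benzyloxy)-2-methoxybenzene | COc1c(OCc2ccccc2)cccc1OCc1ccccc1 | intermediate
3 | 1,3-bis(benzyloxy)-4-bromo-2-methoxybenzene | COc1c(OCc2ccccc2)ccc(Br)c1OCc1ccccc1 | intermediate
4 | 4-(benzyloxy)-2-hydroxybenzaldehyde | O=Cc1ccc(OCc2ccccc2)cc1O | starting material
5 | [2,4-bis(benzyloxy)-3-methoxyphenyl]lithium | [Li]c1ccc(OCc2ccccc2)c(OC)c1OCc1ccccc1 | intermediate
6 | sodium 5-(benzyloxy)-2-formylphenolate | [Na+].[O-]c1cc(OCc2ccccc2)ccc1C=O | intermediate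
7 | [4-(benzyloxy)-2-hydroxyphenyl][2,4-bis(benzyloxy)-3-methoxyphenyl]methanol (racemic) | OC(c1ccc(OCc2ccccc2)cc1O)c1ccc(OCc2ccccc2)c(OC)c1OCc1ccccc1 | intermediate
8 | 3,4-dihydroxybenzonitrile | N#Cc1ccc(O)c(O)c1 | starting material
9 | 3,4-bis(benzyloxy)benzonitrile | N#Cc1ccc(OCc2ccccc2)c(OCc2ccccc2)c1 | intermediate
10 | N-(bromomagnesio) ketimine of 1-[3,4-bis(benzyloxy)phenyl]ethanone | CC(=N[Mg]Br)c1ccc(OCc2ccccc2)c(OCc2ccccc2)c1 | intermediate
11 | N-{1-[3,4-bis(benzyloxy)phenyl]ethylidene}acetamide | CC(=NC(C)=O)c1ccc(OCc2ccccc2)c(OCc2ccccc2)c1 | intermediate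
12 | N-{1-[3,4-bis(benzyloxy)phenyl]ethenyl}acetamide | C=C(NC(C)=O)c1ccc(OCc2ccccc2)c(OCc2ccccc2)c1 | intermediate
13 | (6E)-3-(benzyloxy)-6-{[2,4-bis(benzyloxy)-3-methoxyphenyl]methylidene}cyclohexa-2,4-dien-1-one | COc1c(OCc2ccccc2)ccc(/C=C2\C=CC(OCc3ccccc3)=CC2=O)c1OCc1ccccc1 | intermediate
14 | N-{(4S)-7-(benzyloxy)-2-[3,4-bis(benzyloxy)phenyl]-4-[2,4-bis(benzyloxy)-3-methoxyphenyl]-3,4-dihydro-2H-chromen-2-yl}acetamide (C2 configuration left open; it is lost on elimination) | COc1c(OCc4ccccc4)ccc([C@@H]2c3ccc(OCc4ccccc4)cc3OC(NC(C)=O)(c3ccc(OCc4ccccc4)c(OCc4ccccc4)c3)C2)c1OCc1ccccc1 | intermediate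
15 | (4S)-7-(benzyloxy)-2-[3,4-bis(benzyloxy)phenyl]-4-[2,4-bis(benzyloxy)-3-methoxyphenyl]-4H-chromene | COc1c(OCc4ccccc4)ccc([C@@H]2c3ccc(OCc4ccccc4)cc3OC(c3ccc(OCc4ccccc4)c(OCc4ccccc4)c3)=C2)c1OCc1ccccc1 | intermediate
16 | {(2S,3S,4S)-7-(benzyloxy)-2-[3,4-bis(benzyloxy)phenyl]-4-[2,4-bis(benzyloxy)-3-methoxyphenyl]-3,4-dihydro-2H-chromen-3-yl}borane (boron trans to both aryl groups; drawn as the monoalkylborane) | COc1c(OCc4ccccc4)ccc([C@@H]2c3ccc(OCc4ccccc4)cc3O[C@H](c3ccc(OCc4ccccc4)c(OCc4ccccc4)c3)[C@H]2B)c1OCc1ccccc1 | intermediate
17 | (2R,3S,4S)-7-(benzyloxy)-2-[3,4-bis(benzyloxy)phenyl]-4-[2,4-bis(benzyloxy)-3-methoxyphenyl]-3,4-dihydro-2H-chromen-3-ol | COc1c(OCc4ccccc4)ccc([C@@H]2c3ccc(OCc4ccccc4)cc3O[C@H](c3ccc(OCc4ccccc4)c(OCc4ccccc4)c3)[C@H]2O)c1OCc1ccccc1 | intermediate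
18 | (2R,3S,4R)-2-(3,4-dihydroxyphenyl)-4-(2,4-dihydroxy-3-methoxyphenyl)-3,4-dihydro-2H-chromene-3,7-diol | COc1c(O)ccc([C@@H]2c3ccc(O)cc3O[C@H](c3ccc(O)c(O)c3)[C@H]2O)c1O | target

## Step count and risk

Total step count: 8. Longest linear sequence: 6 (steps 1, 2, 3, 6, 7, 8); steps 4 and 5 form the second branch.

**Step 6 (key step).** Four processes may go wrong.
- Enantiofacial discrimination may be poor, because the ortho-benzyloxy group of ring D twists the aryl group out of the methide plane and crowds the catalyst pocket.
- The aminal 14 may fragment back to the stabilised o-quinone methide and enamide under the achiral sulfonic acid, which would erode the enantiomeric purity at C4.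
- Hydride may transfer from the doubly benzylic C4–H of 15 to the stabilised diarylcarbenium ion, a disproportionation toward a flavylium salt.
- The water released may hydrolyse the enamide.

Fallback, from 3 back to 15, with C4 set by a different bond formation. Bromide 3 is lithiated and borylated to [2,4-bis(benzyloxy)-3-methoxyphenyl]boronic acid F1. A rhodium/chiral bisphosphine-catalysed asymmetric 1,4-addition of F1 to commercial 7-(benzyloxy)coumarin (used in excess of boronic acid to offset protodeboronation) should give (4S)-7-(benzyloxy)-4-[2,4-bis(benzyloxy)-3-methoxyphenyl]chroman-2-one F2. Addition of [3,4-bis(benzyloxy)phenyl]lithium F3, made from commercial 4-bromo-1,2-bis(benzyloxy)benzene and n-BuLi, to the lactone at −78 °C should give the lactol (4S)-7-(benzyloxy)-2-[3,4-bis(benzyloxy)phenyl]-4-[2,4-bis(benzyloxy)-3-methoxyphenyl]chroman-2-ol F4. Catalytic p-TsOH in toluene would dehydrate it to 15.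

**Step 7.** Two processes may go wrong. The β-aryloxy alkylborane 16 may undergo β-elimination, opening ring C before oxidation. The facial bias exerted by the C4 aryl group may be insufficient.

Fallback, from 15 back to 17, replacing hydroboration by oxidation, reduction and stereoconvergent ring closure. Dimethyldioxirane oxidation of the enol ether of 15 in wet acetone, anti to the C4 aryl group, should give the ring-opened (2S,3S)-3-[4-(benzyloxy)-2-hydroxyphenyl]-1-[3,4-bis(benzyloxy)phenyl]-3-[2,4-bis(benzyloxy)-3-methoxyphenyl]-2-hydroxypropan-1-one F5. NaBH4 would reduce it to (1RS,2S,3S)-3-[4-(benzyloxy)-2-hydroxyphenyl]-1-[3,4-bis(benzyloxy)phenyl]-3-[2,4-bis(benzyloxy)-3-methoxyphenyl]propane-1,2-diol F6. Mild acid (PPTS, CH2Cl2) would ionise the p-alkoxybenzylic C1–OH of either epimer, and the phenol should close ring C to the 2,3-trans isomer 17 with the 2-aryl group equatorial.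

**Step 5.** The Grignard reagent may add slowly to the electron-rich nitrile. Acetylation of the metallo-imine may be unselective (diacylation), and hydrolysis on work-up may return the ketone instead of the enamide.

Fallback, from 9 back to 12, by reductive acylation of an oxime. Methyl Grignard addition to 9 with acidic aqueous work-up gives 1-[3,4-bis(benzyloxy)phenyl]ethan-1-one F7. Hydroxylamine converts it into (E)-1-[3,4-bis(benzyloxy)phenyl]ethan-1-one oxime F8. Iron powder, Ac2O and AcOH in toluene at 70 °C should then give 12.

**Step 3.** The very electron-rich benzhydrol 7 may ionise on silica or on traces of acid and self-condense through Friedel–Crafts alkylation. Incomplete addition to the deactivated phenolate aldehyde is the second risk.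

Fallback, from 2 back to 7, forming C4–C4a instead of C4–C1''. Vilsmeier–Haack formylation of 2 gives 2,4-bis(benzyloxy)-3-methoxybenzaldehyde F9. Bromomagnesium 3-(benzyloxy)phenolate F10, from commercial 3-(benzyloxy)phenol and EtMgBr, is then hydroxyalkylated by F9 in toluene. The reaction is ortho-selective and should occur at the position para to the benzyloxy group, giving 7, which would be used without chromatography.

## Further compounds

F1 | step 6 | [2,4-bis(benzyloxy)-3-methoxyphenyl]boronic acid | COc1c(OCc2ccccc2)ccc(B(O)O)c1OCc1ccccc1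
F2 | step 6 | (4S)-7-(benzyloxy)-4-[2,4-bis(benzyloxy)-3-methoxyphenyl]chroman-2-one | COc1c(OCc4ccccc4)ccc([C@@H]2c3ccc(OCc4ccccc4)cc3OC(=O)C2)c1OCc1ccccc1
F3 | step 6 | [3,4-bis(benzyloxy)phenyl]lithium | [Li]c1ccc(OCc2ccccc2)c(OCc2ccccc2)c1
F4 | step 6 | (4S)-7-(benzyloxy)-2-[3,4-bis(benzyloxy)phenyl]-4-[2,4-bis(benzyloxy)-3-methoxyphenyl]chroman-2-ol (C2 epimers) | COc1c(OCc4ccccc4)ccc([C@@H]2c3ccc(OCc4ccccc4)cc3OC(O)(c3ccc(OCc4ccccc4)c(OCc4ccccc4)c3)C2)c1OCc1ccccc1
F5 | step 7 | (2S,3S)-3-[4-(benzyloxy)-2-hydroxyphenyl]-1-[3,4-bis(benzyloxy)phenyl]-3-[2,4-bis(benzyloxy)-3-methoxyphenyl]-2-hydroxypropan-1-one | COc1c(OCc2ccccc2)ccc([C@H](c2ccc(OCc3ccccc3)cc2O)[C@H](O)C(=O)c2ccc(OCc3ccccc3)c(OCc3ccccc3)c2)c1OCc1ccccc1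
F6 | step 7 | (1RS,2S,3S)-3-[4-(benzyloxy)-2-hydroxyphenyl]-1-[3,4-bis(benzyloxy)phenyl]-3-[2,4-bis(benzyloxy)-3-methoxyphenyl]propane-1,2-diol | COc1c(OCc2ccccc2)ccc([C@H](c2ccc(OCc3ccccc3)cc2O)[C@H](O)C(O)c2ccc(OCc3ccccc3)c(OCc3ccccc3)c2)c1OCc1ccccc1
F7 | step 5 | 1-[3,4-bis(benzyloxy)phenyl]ethan-1-one | CC(=O)c1ccc(OCc2ccccc2)c(OCc2ccccc2)c1
F8 | step 5 | (E)-1-[3,4-bis(benzyloxy)phenyl]ethan-1-one oxime | C/C(=N\O)c1ccc(OCc2ccccc2)c(OCc2ccccc2)c1
F9 | step 3 | 2,4-bis(benzyloxy)-3-methoxybenzaldehyde | COc1c(OCc2ccccc2)ccc(C=O)c1OCc1ccccc1
F10 | step 3 | bromomagnesium 3-(benzyloxy)phenolate | Br[Mg]Oc1cccc(OCc2ccccc2)c1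
A1 | alternative 1 | (2R,3S)-7-(benzyloxy)-2-[3,4-bis(benzyloxy)phenyl]-4-methoxychroman-3-ol (C4 epimers) | COC1c2ccc(OCc3ccccc3)cc2O[C@H](c2ccc(OCc3ccccc3)c(OCc3ccccc3)c2)[C@H]1O
A2 | alternative 2 | (2S)-7-(benzyloxy)-2-[3,4-bis(benzyloxy)phenyl]chroman-4-one | O=C1C[C@@H](c2ccc(OCc3ccccc3)c(OCc3ccccc3)c2)Oc2cc(OCc3ccccc3)ccc12
A3 | alternative 2 | (2S)-7-(benzyloxy)-2-[3,4-bis(benzyloxy)phenyl]-4-[2,4-bis(benzyloxy)-3-methoxyphenyl]-2H-chromene | COc1c(OCc2ccccc2)ccc(C2=C[C@@H](c3ccc(OCc4ccccc4)c(OCc4ccccc4)c3)Oc3cc(OCc4ccccc4)ccc23)c1OCc1ccccc1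
A4 | alternative 3 | 5-(benzyloxy)-2-{(1S,2E)-1-[2,4-bis(benzyloxy)-3-methoxyphenyl]-3-[3,4-bis(benzyloxy)phenyl]prop-2-en-1-yl}phenol | COc1c(OCc2ccccc2)ccc([C@@H](/C=C/c2ccc(OCc3ccccc3)c(OCc3ccccc3)c2)c2ccc(OCc3ccccc3)cc2O)c1OCc1ccccc1
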